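Locants: the flavone unit has rings A/C (C2–C8a) and ring B (C1'–C6'). The flavonol unit has rings A''/C'' (C2''–C8a'') and an anisyl ring (C1'''–C6''').
Cuts: the biaryl bond C6''–C3' goes first, giving unprotected 3,7-dihydroxy-4'-methoxyflavone (C–H partner) and a flavone 3'-triflate (C–O partner). The flavonol is then cut at O1''–C2'' and C3''–OH (Algar–Flynn–Oyamada) and at the enone Cα=Cβ bond (Claisen–Schmidt). The flavone is cut only at O–Tf and 7-O–CH3, back to natural diosmetin.
Forward: ring C'' is closed on a chalcone made from resacetophenone and anisaldehyde, and rings A, C and B of the flavone arrive ready-made. The two complete halves are joined in the last step, which releases the target itself.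
Enabling feature: in ring A'', C6''–H is the only C–H ortho to the free 7''-OH that still has a hydrogen neighbour (C5''–H), because C8''–H is walled in by O1'' and O7''. In ring B, C3' lies next to the 4'-OMe group, exactly where diosmetin carries its phenolic OH. An O-boryl group on O7'' can therefore steer an iridium C–H borylation to C6'', and the 3'-oxygen can leave as triflate. All helpers (O–B, C–B, OTf) are lost in the same flask.
Stereochemistry: none has to be set.

Key step: step 5

Assumption: the SMILES holds no stereocentre and the C6''–C3' axis carries only two ortho substituents (7''-OH, 4'-OMe), so it turns freely at room temperature. The target is therefore made as the one achiral compound.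
Remark: B2eg2 is 2,2'-bi(1,3,2-dioxaborolane), treated as a stock reagent obtainable from tetrahydroxydiboron and ethylene glycol.

Step 1
Reactants: 1 diosmetin (5,7-dihydroxy-2-(3-hydroxy-4-methoxyphenyl)-4H-chromen-4-one)
Product: 2 7-O-methyldiosmetin (5-hydroxy-2-(3-hydroxy-4-methoxyphenyl)-7-methoxy-4H-chromen-4-one)
Conditions: MeI (1.05 equiv), K2CO3 (1.0 equiv), DMF, 0 °C → rt
Reagents that add atoms: iodomethane, CI
Why: Williamson O-methylation; the 7-OH, para to the C4 carbonyl (a vinylogous acid), is by far the most acidic phenol, so one equivalent of carbonate should ionise only it, while the guaiacol-type 3'-OH stays protonated and the 5-OH is locked in a hydrogen bond to C4=O.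

Step 2
Reactants: 2 7-O-methyldiosmetin
Product: 3 flavone 3'-triflate (5-(5-hydroxy-7-methoxy-4-oxo-4H-chromen-2-yl)-2-methoxyphenyl trifluoromethanesulfonate)
Conditions: PhNTf2 (1.05 equiv), K2CO3, DMF, rt
Reagents that add atoms: N-phenylbis(trifluoromethanesulfonimide), O=S(=O)(N(c1ccccc1)S(=O)(=O)C(F)(F)F)C(F)(F)F
Why: Phenol triflation with a mild triflyl-transfer reagent; only the free 3'-OH should react because the 5-OH is chelated to C4=O and hindered, which turns the native oxygen at C3' into the leaving group for the union.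

Step 3
Reactants: 4 2',4'-dihydroxyacetophenone (resacetophenone); 5 4-methoxybenzaldehyde
Product: 6 (E)-2',4'-dihydroxy-4-methoxychalcone ((E)-1-(2,4-dihydroxyphenyl)-3-(4-methoxyphenyl)prop-2-en-1-one)
Conditions: KOH (50 % aq), EtOH, rt; HCl aq
Reagents that add atoms: none
Why: Claisen–Schmidt condensation (aldol addition, then E1cB loss of water); 5 has no α-hydrogen, so only the methyl ketone of 4 enolises, and the conjugated E-enone is the thermodynamic product.

Step 4
Reactants: 6 (E)-2',4'-dihydroxy-4-methoxychalcone
Product: 8 3,7-dihydroxy-4'-methoxyflavone (3,7-dihydroxy-2-(4-methoxyphenyl)-4H-chromen-4-one), via trans-3-hydroxyflavanone 7 (not isolated)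
Conditions: H2O2 (30 % aq), NaOH aq, MeOH, 0 °C → rt; HCl aq
Reagents that add atoms: hydrogen peroxide, OO
Why: Algar–Flynn–Oyamada reaction; hydroperoxide attacks the enone and the 2'-phenoxide closes the six-membered ring C'' (O1''–C2'') to racemic trans-7, which a second equivalent of peroxide dehydrogenates to the flavonol, the absence of a 6'-substituent favouring flavonol over aurone and both transient stereocentres vanishing.

Step 5
Reactants: 8 3,7-dihydroxy-4'-methoxyflavone; 3 flavone 3'-triflate
Product: 11 target, via bis-O-boryl flavonol 9 (not isolated), via C6''-boronate 10 (not isolated)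
Conditions: B2eg2 (2.0 equiv), [Ir(OMe)(cod)]2 (3 mol %), dtbpy (6 mol %), Et3N, THF, Ar, rt → 80 °C; then 3, Pd(OAc)2/SPhos (5/10 mol %), K3PO4 aq (degassed), 50 °C; work-up at pH 4
Reagents that add atoms: 2,2'-bi(1,3,2-dioxaborolane) (B2eg2), B1(OCCO1)B1OCCO1 (its boron groups stand in 9 and 10 only; none of its atoms stays in 11)
Why: The diboron first turns both acidic OH groups of 8 into O-boryl ethers (loss of H2), which masks them and makes O7'' a directing group, and the Ir(III) tris(boryl)–bipyridine catalyst then cleaves a C–H bond ortho to that group through the known attraction between the electron-rich O–B oxygen and the electron-poor bipyridine rim. Of the two ortho positions only C6''–H has a hydrogen neighbour (C5''–H), whereas C8''–H lies between O1'' and O7'' and is closed to the bulky catalyst, so boron should enter at C6''. Pd(0) then inserts into the C3'–OTf bond of 3, the base-activated C6'' boronate transmetallates, reductive elimination forms the C6''–C3' bond, and the aqueous base hydrolyses the two O–B bonds, so 11 should be released without any protecting-group step. The closest known reaction types are the traceless O-boryl-directed ortho C–H borylation of phenols and the one-pot C–H borylation/Suzuki–Miyaura sequence. No ring is closed and no stereocentre is formed. The step needs C6''–H to react ahead of C8''–H, C5''–H (peri to C4''=O) and the C–H ortho to the 4'''-OMe group, which the O-boryl direction, the electron-poor ring A'' and the limited diboron should secure, while 3 meets the flask only after water has stopped the borylation and its chelated 5-OH and both pyranones are inert to Pd/phosphate.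

Compound list
1 | diosmetin | COc1ccc(cc1O)-c1cc(=O)c2c(O)cc(O)cc2o1 | starting material
2 | 7-O-methyldiosmetin (5,3'-dihydroxy-7,4'-dimethoxyflavone) | COc1ccc(cc1O)-c1cc(=O)c2c(O)cc(OC)cc2o1 | intermediate
3 | 5-(5-hydroxy-7-methoxy-4-oxo-4H-chromen-2-yl)-2-methoxyphenyl trifluoromethanesulfonate | COc1ccc(cc1OS(=O)(=O)C(F)(F)F)-c1cc(=O)c2c(O)cc(OC)cc2o1 | intermediate
4 | 2',4'-dihydroxyacetophenone | CC(=O)c1ccc(O)cc1O | starting material
5 | 4-methoxybenzaldehyde | COc1ccc(C=O)cc1 | starting material
6 | (E)-1-(2,4-dihydroxyphenyl)-3-(4-methoxyphenyl)prop-2-en-1-one | COc1ccc(/C=C/C(=O)c2ccc(O)cc2O)cc1 | intermediate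
7 | trans-3,7-dihydroxy-2-(4-methoxyphenyl)chroman-4-one (racemic, one enantiomer drawn; not isolated) | COc1ccc(cc1)[C@@H]2[C@H](C(=O)c3ccc(O)cc3O2)O | intermediate
8 | 3,7-dihydroxy-2-(4-methoxyphenyl)-4H-chromen-4-one | COc1ccc(cc1)-c1oc2cc(O)ccc2c(=O)c1O | intermediate
9 | 3,7-bis[(1,3,2-dioxaborolan-2-yl)oxy]-2-(4-methoxyphenyl)-4H-chromen-4-one (not isolated) | COc1ccc(cc1)-c1oc2cc(OB3OCCO3)ccc2c(=O)c1OB1OCCO1 | intermediate
10 | 6-(1,3,2-dioxaborolan-2-yl)-3,7-bis[(1,3,2-dioxaborolan-2-yl)oxy]-2-(4-methoxyphenyl)-4H-chromen-4-one (not isolated) | COc1ccc(cc1)-c1oc2cc(OB3OCCO3)c(B3OCCO3)cc2c(=O)c1OB1OCCO1 | intermediate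
11 | 3,7-dihydroxy-6-[5-(5-hydroxy-7-methoxy-4-oxo-4H-chromen-2-yl)-2-methoxyphenyl]-2-(4-methoxyphenyl)-4H-chromen-4-one | COc1ccc(-c2oc3cc(O)c(-c4cc(-c5cc(=O)c6c(O)cc(OC)cc6o5)ccc4OC)cc3c(=O)c2O)cc1 | target

Total step count: 5. Longest linear sequence: 3 steps (1 → 2 → 3 → 11, or 4 + 5 → 6 → 8 → 11).

Steps most likely to fail

Step 5. Site selection in the C–H borylation may leak to the C–H ortho to the 4'''-methoxy group. The ortho-oxygenated boronate may also protodeboronate before it transmetallates. The fallback sets out from 3 and 5 and comes back at 11; the C6'' handle is bought instead of being made by C–H activation. Miyaura borylation of 3 (B2pin2, Pd(dppf)Cl2, KOAc, dioxane, 90 °C) gives the flavone 3'-pinacolboronate F1. Purchased 1-(5-bromo-2,4-dihydroxyphenyl)ethanone F2 already carries bromine at the future C6''. It is condensed with 5 (KOH, EtOH) to the 5'-bromochalcone F3 and oxidised (H2O2, NaOH, MeOH) to 6-bromo-3,7-dihydroxy-4'-methoxyflavone F4. Suzuki–Miyaura coupling of F1 with F4 (Pd(OAc)2/SPhos, K3PO4, dioxane/H2O, 80 °C) gives 11.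

Step 4. The 4'-phenoxide pushes electron density into the enone, so hydroperoxide addition may stall. Five-membered ring closure or oxidative cleavage may then take over. The fallback sets out from 4 and comes back at 8; the phenol is masked so that no phenoxide deactivates the enone. Selective benzylation of the non-chelated 4-OH of 4 (BnBr, K2CO3, acetone, reflux) gives 4-benzyloxy-2-hydroxyacetophenone F5. Condensation with 5 (KOH, EtOH) gives the 4'-benzyloxychalcone F6. The Algar–Flynn–Oyamada reaction gives 7-benzyloxy-3-hydroxy-4'-methoxyflavone F7. Hydrogenolysis (H2, Pd/C, THF/MeOH) gives 8.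

Step 1. Site selectivity between the 7-OH and the 3'-OH may be lost, with over-alkylation as the result. The fallback sets out from 1 and comes back at 2; the differing lability of aryl acetates replaces the differing acidity of the phenols. Peracetylation (Ac2O, pyridine) gives diosmetin triacetate F8. Treatment with MeI and K2CO3 in dry acetone at reflux exchanges only the most activated ester, the 7-acetate para to the carbonyl, for a methyl ether and gives 7-O-methyldiosmetin 5,3'-diacetate F9. Methanolysis (K2CO3 cat., MeOH) gives 2.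

Further compounds
F1 | step 5 | 5-hydroxy-7-methoxy-2-[4-methoxy-3-(4,4,5,5-tetramethyl-1,3,2-dioxaborolan-2-yl)phenyl]-4H-chromen-4-one | COc1ccc(cc1B3OC(C)(C)C(C)(C)O3)-c1cc(=O)c2c(O)cc(OC)cc2o1
F2 | step 5 | 1-(5-bromo-2,4-dihydroxyphenyl)ethanone (purchased) | CC(=O)c1cc(Br)c(O)cc1O
F3 | step 5 | (E)-1-(5-bromo-2,4-dihydroxyphenyl)-3-(4-methoxyphenyl)prop-2-en-1-one | COc1ccc(/C=C/C(=O)c2cc(Br)c(O)cc2O)cc1
F4 | step 5 | 6-bromo-3,7-dihydroxy-2-(4-methoxyphenyl)-4H-chromen-4-one | COc1ccc(cc1)-c1oc2cc(O)c(Br)cc2c(=O)c1O
F5 | step 4 | 1-[4-(benzyloxy)-2-hydroxyphenyl]ethanone | CC(=O)c1ccc(OCc2ccccc2)cc1O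
F6 | step 4 | (E)-1-[4-(benzyloxy)-2-hydroxyphenyl]-3-(4-methoxyphenyl)prop-2-en-1-one | COc1ccc(/C=C/C(=O)c2ccc(OCc3ccccc3)cc2O)cc1
F7 | step 4 | 7-(benzyloxy)-3-hydroxy-2-(4-methoxyphenyl)-4H-chromen-4-one | COc1ccc(cc1)-c1oc2cc(OCc3ccccc3)ccc2c(=O)c1O
F8 | step 1 | diosmetin 5,7,3'-triacetate | COc1ccc(cc1OC(C)=O)-c1cc(=O)c2c(OC(C)=O)cc(OC(C)=O)cc2o1
F9 | step 1 | 7-O-methyldiosmetin 5,3'-diacetate | COc1ccc(cc1OC(C)=O)-c1cc(=O)c2c(OC(C)=O)cc(OC)cc2o1
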